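## Retrosynthetic overview
1. Ring B, the only ring that has to be made, is cut at C1–C8a. This leads back to an open-chain (2R,3R)-dibenzylbutane-1,4-diol diacetate with both phenols free.
2. In the forward direction this bond is made last. The syringyl phenol is dehydrogenated to its p-quinone methide, and the guaiacyl ring attacks it para to OMe, which also sets C1.
3. The diacetate comes from a (2R,3R)-dibenzylsuccinate half-ester by reduction and alcohol-selective acetylation.
4. Both backbone stereocentres come from one double asymmetric hydrogenation of an (E,E)-dibenzylidenesuccinate.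
5. The diene comes from vanillin, syringaldehyde and dimethyl succinate by two Stobbe condensations, with no protecting groups. Ring order: ring B only, in the final step.

Assumption: the (S,S)-ligand is taken to give the (R,R)-product, by analogy with its known sense on benzylidenesuccinate half-esters; if a test run shows the opposite sense, the (R,R)-ligand is used instead.

## Route

Step 1
Reactants: 1 vanillin; 2 dimethyl succinate
Product: 4 dimethyl (E)-2-(4-hydroxy-3-methoxybenzylidene)succinate, via Stobbe half-ester 3 (not isolated)
Conditions: LiOMe (3 equiv), MeOH, reflux, 36 h; then conc. H2SO4 (2 equiv), same flask, reflux, 12 h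
Reagents that add atoms: methanol (CO)
Why: Stobbe condensation followed by Fischer esterification, in which the succinate enolate adds to the aldehyde, the aldolate lactonises on the distal ester, irreversible E1cB opening of that lactone gives the (E)-half-ester carboxylate even from the phenoxide form of vanillin, and acidifying the same methanol solution then re-esterifies the acid so that a second enolisation is possible.

Step 2
Reactants: 4 dimethyl (E)-2-(4-hydroxy-3-methoxybenzylidene)succinate; 5 syringaldehyde
Product: 6 (2E,3E)-2-(4-hydroxy-3-methoxybenzylidene)-3-(4-hydroxy-3,5-dimethoxybenzylidene)succinic acid 4-methyl ester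
Conditions: LiOMe (4 equiv), MeOH, reflux, 48 h; then 2 M HCl, 0 °C
Reagents that add atoms: none
Why: Second Stobbe condensation at the remaining CH2 group, which is both alpha to an ester and allylic, where the same lactonise-and-open mechanism leaves the free acid on the vanillylidene carbon and gives the (E,E)-diene because each aryl group ends up trans to its own carboxyl group.

Step 3
Reactants: 6 (2E,3E)-dibenzylidenesuccinic acid 4-methyl ester
Product: 7 (2R,3R)-2-(4-hydroxy-3-methoxybenzyl)-3-(4-hydroxy-3,5-dimethoxybenzyl)succinic acid 4-methyl ester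
Conditions: [Rh(cod)((S,S)-Et-DuPhos)]BF4 (1 mol%), NaOMe (10 mol%), H2 (20 bar), MeOH, 40 °C
Reagents that add atoms: none
Why: Proposed new method: a double asymmetric hydrogenation in which each trisubstituted C=C of the twisted diene is a beta-aryl itaconate-type unit that can chelate the cationic monovalent rhodium centre through the alkene and the carbonyl group on the neighbouring carbon, so the C2-symmetric bisphospholane delivers H2 to the same sense of face at both alkenes and sets both stereocentres as (2R,3R), any single mismatch ending in a separable (2R,3S)- or (2S,3R)-diastereomer and thereby raising the ee of 7, the closest known reaction type being the Rh–DuPhos hydrogenation of Stobbe-derived benzylidenesuccinate half-esters.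

Step 4
Reactants: 7 (2R,3R)-dibenzylsuccinic acid 4-methyl ester
Product: 8 (2R,3R)-2-(4-hydroxy-3-methoxybenzyl)-3-(4-hydroxy-3,5-dimethoxybenzyl)butane-1,4-diol
Conditions: LiAlH4 (5 equiv), THF, 0 °C to reflux; then 1 M HCl, 0 °C
Reagents that add atoms: none
Why: LiAlH4 reduction of the ester and the carboxylate to primary alcohols, in which the three acidic protons leave first as H2, the excess hydride reduces both carbonyl groups at reflux, and the two stereocentres survive because hydride addition is much faster than enolisation.

Step 5
Reactants: 8 (2R,3R)-tetraol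
Product: 9 (2R,3R)-2-(4-hydroxy-3-methoxybenzyl)-3-(4-hydroxy-3,5-dimethoxybenzyl)butane-1,4-diyl diacetate
Conditions: vinyl acetate (6 equiv), immobilised Candida antarctica lipase B, 2-MeTHF, 40 °C
Reagents that add atoms: vinyl acetate (C=COC(C)=O)
Why: Lipase-catalysed irreversible transesterification, in which the acetyl-enzyme formed from vinyl acetate is taken up only by the primary aliphatic hydroxyl groups because phenols are not accepted as nucleophiles by this serine hydrolase, the released vinyl alcohol tautomerises to acetaldehyde so the reaction cannot reverse, and no stereocentre is involved.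

Step 6
Reactants: 9 (2R,3R)-seco-diacetate
Product: 11 [(1S,2R,3R)-7-hydroxy-1-(4-hydroxy-3,5-dimethoxyphenyl)-6-methoxy-1,2,3,4-tetrahydronaphthalene-2,3-diyl]bis(methylene) diacetate, via syringyl p-quinone methide 10 (not isolated)
Conditions: DDQ (1.0 equiv, slow addition), CH2Cl2/(CF3)2CHOH 4:1, −30 °C to 0 °C
Reagents that add atoms: none
Why: Proposed new method: a site-selective dehydrogenative p-quinone methide Friedel–Crafts cyclisation in which DDQ removes the phenolic hydrogen and one benzylic hydrogen from the more electron-rich 2,6-dimethoxyphenol, whose O–H bond is weaker and whose oxidation potential is lower than those of the guaiacol, to give the symmetrical quinone methide 10, the hydrogen-bond-donating but non-nucleophilic fluoroalcohol then activates its carbonyl group, the acetates rule out capture by oxygen, and C6 of the guaiacyl ring (para to OMe) attacks the exocyclic carbon through a half-chair transition state in which both CH2OAc groups and the syringyl group are equatorial, which sets C1 as (S), trans to C2, and leaves C2 and C3 untouched, the closest known reaction types being Ag2O- or DDQ-generated p-quinone methide-initiated cyclisations and the acid-induced conversion of lariciresinol-type lignans into isolariciresinols.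

## Compound list
1 | vanillin (4-hydroxy-3-methoxybenzaldehyde) | COc1cc(C=O)ccc1O | starting material
2 | dimethyl succinate | COC(=O)CCC(=O)OC | starting material
3 | (E)-4-(4-hydroxy-3-methoxyphenyl)-3-(methoxycarbonyl)but-3-enoic acid (Stobbe half-ester) | OC(=O)C/C(=C\c1ccc(O)c(OC)c1)C(=O)OC | intermediate
4 | dimethyl (E)-2-(4-hydroxy-3-methoxybenzylidene)succinate | COC(=O)C/C(=C\c1ccc(O)c(OC)c1)C(=O)OC | intermediate
5 | syringaldehyde (4-hydroxy-3,5-dimethoxybenzaldehyde) | COc1cc(C=O)cc(OC)c1O | starting material
6 | (2E,3E)-2-(4-hydroxy-3-methoxybenzylidene)-3-(4-hydroxy-3,5-dimethoxybenzylidene)succinic acid 4-methyl ester | COc1cc(/C=C(C(=O)O)\C(=C/c2cc(OC)c(O)c(OC)c2)C(=O)OC)ccc1O | intermediate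
7 | (2R,3R)-2-(4-hydroxy-3-methoxybenzyl)-3-(4-hydroxy-3,5-dimethoxybenzyl)succinic acid 4-methyl ester | COc1cc(C[C@@H](C(=O)O)[C@H](C(=O)OC)Cc2cc(OC)c(O)c(OC)c2)ccc1O | intermediate
8 | (2R,3R)-2-(4-hydroxy-3-methoxybenzyl)-3-(4-hydroxy-3,5-dimethoxybenzyl)butane-1,4-diol | COc1cc(C[C@@H](CO)[C@H](CO)Cc2cc(OC)c(O)c(OC)c2)ccc1O | intermediate
9 | (2R,3R)-2-(4-hydroxy-3-methoxybenzyl)-3-(4-hydroxy-3,5-dimethoxybenzyl)butane-1,4-diyl diacetate | COc1cc(C[C@@H](COC(C)=O)[C@H](COC(C)=O)Cc2cc(OC)c(O)c(OC)c2)ccc1O | intermediate
10 | (2R,3R)-2-(4-hydroxy-3-methoxybenzyl)-3-[(3,5-dimethoxy-4-oxocyclohexa-2,5-dien-1-ylidene)methyl]butane-1,4-diyl diacetate (syringyl p-quinone methide) | COc1cc(C[C@@H](COC(C)=O)[C@H](COC(C)=O)C=C2C=C(OC)C(=O)C(OC)=C2)ccc1O | intermediate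
11 | [(1S,2R,3R)-7-hydroxy-1-(4-hydroxy-3,5-dimethoxyphenyl)-6-methoxy-1,2,3,4-tetrahydronaphthalene-2,3-diyl]bis(methylene) diacetate, all-trans | COc1cc2c(cc1O)[C@H](c1cc(OC)c(O)c(OC)c1)[C@@H](COC(C)=O)[C@H](COC(C)=O)C2 | target

## Step count and weak points
Total step count: 6. Longest linear sequence: 6 steps, from 1 and 2 to 11.

**Step 6 (most likely to fail).**
- Competing oxidation at the guaiacol would give the regioisomeric tetralin.
- The doubly benzylic C1–H of 11 can be over-oxidised.
- Tautomerisation of 10 to the styrene would erode the C2 configuration.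

The fallback sets out from 9 and comes back at 11. TIPSCl and imidazole in DMF at 0 °C silylate the less hindered guaiacyl OH, because the syringyl OH is flanked by two OMe groups. This gives guaiacyl O-TIPS seco-diacetate F1. With a single free phenol left, Ag2O in CH2Cl2 can only give O-TIPS syringyl quinone methide F2. F2 is filtered from the silver residues, cooled to −78 °C and closed with BF3·OEt2 to 7-O-TIPS aryltetralin diacetate F3. Bu4NF buffered with AcOH then removes the silyl group without touching the acetates and gives 11.

**Step 3.**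
- The diene may take up H2 in a 1,4-sense and stall at the tetrasubstituted dibenzylbutenedioate.
- The second addition may be substrate-controlled and give the wrong diastereomer.

The fallback sets out from 3, isolated by acid work-up before the esterification stage of step 1, and comes back at 8.
- Single hydrogenation of 3 with the same rhodium catalyst, on its standard substrate class, gives (R)-vanillylsuccinic acid 1-methyl ester F4.
- The potassium salt of F4 is reduced at the ester with Ca(BH4)2 in EtOH and acidified to (R)-4-vanillylbutyrolactone F5. Its stereocentre is beta to the carbonyl group and cannot epimerise.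
- NaOMe-mediated condensation of F5 with 5 in refluxing MeOH gives (E)-syringylidene lactone F6.
- H2 over Pd/C adds anti to the vanillyl group and gives cis-dibenzyl lactone F7.
- NaOMe in MeOH equilibrates F7 to trans-dibenzyl lactone F8, and LiAlH4 opens F8 to 8.

**Step 5.** The beta-branched, crowded primary alcohols may be poor lipase substrates, so the reaction may stall at a monoacetate.

The fallback sets out from 8 and comes back at 9. Ac2O in pyridine acetylates all four hydroxyl groups to seco-tetraacetate F9. Pyrrolidine (2.2 equiv, CH2Cl2, 0 °C) then cleaves only the two aryl acetates by aminolysis, because aryl esters are far better acyl donors than alkyl esters. This gives 9.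

## Further compounds
F1 | step 6 | guaiacyl O-TIPS seco-diacetate (9 with the guaiacyl OH as its triisopropylsilyl ether) | COc1cc(C[C@@H](COC(C)=O)[C@H](COC(C)=O)Cc2cc(OC)c(O)c(OC)c2)ccc1O[Si](C(C)C)(C(C)C)C(C)C
F2 | step 6 | O-TIPS syringyl quinone methide (10 with the guaiacyl OH as its triisopropylsilyl ether) | COc1cc(C[C@@H](COC(C)=O)[C@H](COC(C)=O)C=C2C=C(OC)C(=O)C(OC)=C2)ccc1O[Si](C(C)C)(C(C)C)C(C)C
F3 | step 6 | 7-O-TIPS aryltetralin diacetate ((1S,2R,3R), 11 with the C7 OH as its triisopropylsilyl ether) | COc1cc2c(cc1O[Si](C(C)C)(C(C)C)C(C)C)[C@H](c1cc(OC)c(O)c(OC)c1)[C@@H](COC(C)=O)[C@H](COC(C)=O)C2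
F4 | step 3 | (R)-vanillylsuccinic acid 1-methyl ester ((3R)-4-(4-hydroxy-3-methoxyphenyl)-3-(methoxycarbonyl)butanoic acid) | OC(=O)C[C@@H](Cc1ccc(O)c(OC)c1)C(=O)OC
F5 | step 3 | (R)-4-vanillylbutyrolactone ((4R)-4-(4-hydroxy-3-methoxybenzyl)dihydrofuran-2(3H)-one) | O=C1C[C@@H](Cc2ccc(O)c(OC)c2)CO1
F6 | step 3 | (E)-syringylidene lactone ((3E,4R)-3-(4-hydroxy-3,5-dimethoxybenzylidene)-4-(4-hydroxy-3-methoxybenzyl)dihydrofuran-2(3H)-one) | O=C1/C(=C/c2cc(OC)c(O)c(OC)c2)[C@@H](Cc2ccc(O)c(OC)c2)CO1
F7 | step 3 | cis-dibenzyl lactone ((3S,4R)-3-(4-hydroxy-3,5-dimethoxybenzyl)-4-(4-hydroxy-3-methoxybenzyl)dihydrofuran-2(3H)-one) | O=C1[C@@H](Cc2cc(OC)c(O)c(OC)c2)[C@@H](Cc2ccc(O)c(OC)c2)CO1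
F8 | step 3 | trans-dibenzyl lactone ((3R,4R)-3-(4-hydroxy-3,5-dimethoxybenzyl)-4-(4-hydroxy-3-methoxybenzyl)dihydrofuran-2(3H)-one) | O=C1[C@H](Cc2cc(OC)c(O)c(OC)c2)[C@@H](Cc2ccc(O)c(OC)c2)CO1
F9 | step 5 | seco-tetraacetate ((2R,3R), 8 with all four hydroxyl groups acetylated) | COc1cc(C[C@@H](COC(C)=O)[C@H](COC(C)=O)Cc2cc(OC)c(OC(C)=O)c(OC)c2)ccc1OC(C)=O
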